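**Plan**
- Retrosynthesis: the benzyl ester and the dioxolane are removed last; ring B is cut at C1–C2 and C5–C6 into an oct-2-ynoate (C1, C6, carboxyl, pentyl) and a four-carbon vinylketene acetal (C2–C5) that already carries the ring-A aroyl group on oxygen.
- Enabling feature: ring B has its carboxyl at C1 between a free C2–OH and the C6 pentyl group, with the only acylated oxygen at C4; this maps C2 onto a ketene-acetal carbon and C4–O onto the enol-ester oxygen of an acetoacetate-derived diene.
- The diene is traced to the enol ester of methyl acetoacetate with the ring-A acid, and that acid to a lateral (benzylic) acylation of a purchased orsellinate dimethyl ether.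
- Forward order: ring A is bought; its side chain is built, masked and the acid activated (steps 1–4); the acid is hung on methyl acetoacetate and turned into the diene (steps 5–6); ring B is formed in step 8; two unmasking steps finish.
- Stereochemistry: the target has no stereocentre; the only stereo-element on the way, the E geometry of enol ester 9, serves the γ-deprotonation and disappears in the diene.

Key step: step 8

Remark: the target contains no stereogenic element, so "single enantiomer" is read as the one achiral compound. Deprotonated forms of a numbered compound (lithiated species, enolates, carboxylate salts) are not numbered separately.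

**Step 1**
Reactants: 1 methyl 2,4-dimethoxy-6-methylbenzoate; 2 N-methoxy-N-methylbutanamide
Product: 4 methyl 2,4-dimethoxy-6-(2-oxopentyl)benzoate, via lithium hemiaminal alkoxide 3 (not isolated)
Conditions: LDA, THF, −78 °C; then 2, −78 °C; AcOH quench
Reagents that add atoms: none
Why: Lateral lithiation of the o-toluate followed by Weinreb amide acylation should give the ketone only at the quench, because the chelated tetrahedral adduct 3 (racemic, transient) prevents over-addition and proton transfer to the benzylic anion.

**Step 2**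
Reactants: 4 methyl 2,4-dimethoxy-6-(2-oxopentyl)benzoate
Product: 5 methyl 2,4-dimethoxy-6-[(2-propyl-1,3-dioxolan-2-yl)methyl]benzoate
Conditions: TMSOCH2CH2OTMS, TMSOTf (cat.), CH2Cl2, −78 → −20 °C; pyridine quench
Reagents that add atoms: 1,2-bis(trimethylsilyloxy)ethane, C[Si](C)(C)OCCO[Si](C)(C)C
Why: Noyori ketalisation should mask the ketone at low temperature, conditions too mild for acid-induced enol lactonisation of the keto ester to the isocoumarin.

**Step 3**
Reactants: 5 methyl 2,4-dimethoxy-6-[(2-propyl-1,3-dioxolan-2-yl)methyl]benzoate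
Product: 6 2,4-dimethoxy-6-[(2-propyl-1,3-dioxolan-2-yl)methyl]benzoic acid
Conditions: KOH, DMSO/H2O, 90 °C; then cold 1 M HCl to pH 4
Reagents that add atoms: potassium hydroxide, [K+].[OH-]
Why: Saponification of the di-ortho-substituted benzoate needs forcing hydroxide in aqueous DMSO, which the dioxolane and aryl ethers tolerate, and cold acidification to pH 4 only should keep the ketal intact.

**Step 4**
Reactants: 6 2,4-dimethoxy-6-[(2-propyl-1,3-dioxolan-2-yl)methyl]benzoic acid
Product: 7 2,4-dimethoxy-6-[(2-propyl-1,3-dioxolan-2-yl)methyl]benzoyl chloride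
Conditions: Ghosez reagent, CH2Cl2, 0 °C → rt; concentrated and used at once
Reagents that add atoms: 1-chloro-N,N,2-trimethylprop-1-en-1-amine, CC(C)=C(Cl)N(C)C
Why: Acid chloride formation with Ghosez's α-chloroenamine runs under neutral conditions without liberating HCl, which should spare the acid-labile dioxolane.

**Step 5**
Reactants: 7 2,4-dimethoxy-6-[(2-propyl-1,3-dioxolan-2-yl)methyl]benzoyl chloride; 8 methyl acetoacetate
Product: 9 methyl (2E)-3-({2,4-dimethoxy-6-[(2-propyl-1,3-dioxolan-2-yl)methyl]benzoyl}oxy)but-2-enoate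
Conditions: Et3N, DMAP (cat.), DMPU/CH2Cl2, 0 °C → rt
Reagents that add atoms: none
Why: O-acylation of the β-keto ester enolate should prevail because the non-chelated ammonium enolate in a dipolar aprotic medium meets a hard, hindered aroyl electrophile, and these conditions should favour the E enol ester with the methyl group cis to the ester.

**Step 6**
Reactants: 9 methyl (2E)-3-({2,4-dimethoxy-6-[(2-propyl-1,3-dioxolan-2-yl)methyl]benzoyl}oxy)but-2-enoate
Product: 10 4-[(tert-butyldimethylsilyl)oxy]-4-methoxybuta-1,3-dien-2-yl 2,4-dimethoxy-6-[(2-propyl-1,3-dioxolan-2-yl)methyl]benzoate (ketene acetal geometry not controlled and immaterial)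
Conditions: LiHMDS, TBSCl, THF/DMPU, −78 → 0 °C (base added last); non-aqueous work-up, used crude
Reagents that add atoms: tert-butyldimethylsilyl chloride, CC(C)(C)[Si](C)(C)Cl
Why: Proposed new method: the γ-methyl of 9 lies cis to the ester carbonyl and is the only readily acidic C–H, so the hindered, non-nucleophilic amide should form the cross-conjugated dienolate (vinylogous ester enolisation), which DMPU-activated TBSCl already present silylates on oxygen before the di-ortho-substituted aroyl group can migrate or be expelled; the closest known reaction type is γ-deprotonation/O-silylation of 3-alkoxy- and 3-silyloxybut-2-enoates to Brassard- and Chan-type vinylketene acetals, not yet shown with a 3-acyloxy substituent.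

**Step 7**
Reactants: 11 oct-2-ynoic acid
Product: 12 benzyl oct-2-ynoate
Conditions: BnBr, K2CO3, DMF, rt
Reagents that add atoms: benzyl bromide, BrCc1ccccc1
Why: SN2 O-alkylation of the carboxylate with benzyl bromide under mild carbonate base should esterify without isomerising the ynoate to the allenoate.

**Step 8**
Reactants: 10 4-[(tert-butyldimethylsilyl)oxy]-4-methoxybuta-1,3-dien-2-yl 2,4-dimethoxy-6-[(2-propyl-1,3-dioxolan-2-yl)methyl]benzoate; 12 benzyl oct-2-ynoate
Product: 15 benzyl 4-({2,4-dimethoxy-6-[(2-propyl-1,3-dioxolan-2-yl)methyl]benzoyl}oxy)-2-hydroxy-6-pentylbenzoate, via cyclohexa-1,4-diene cycloadduct 13 (not isolated), via aryl silyl ether 14 (not isolated)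
Conditions: 12 (3 equiv), toluene, 110 °C, sealed tube; then TBAF, AcOH, THF, 0 °C
Reagents that add atoms: none
Why: Proposed new method: the donor oxygens at C1 and C3 of diene 10 place the largest HOMO coefficient on the terminal CH2, which bonds to the β-carbon of ynoate 12 while the acetal carbon bonds to the α-carbon in an asynchronous normal-demand [4+2] cycloaddition giving 13; 1,4-elimination of methanol aromatises 13 to 14 and buffered fluoride removes the silyl group, any surviving 13 converging on the same phenol through the cyclohexadienone. The closest known reaction type is the Diels–Alder benzannulation of 1,1-dialkoxy-3-silyloxy- and 1-alkoxy-1,3-bis(silyloxy)butadienes with alk-2-ynoates to 6-alkylresorcylates; new here is the acyloxy group at C3 of the diene. Ring B, the only ring formed, closes in the cycloaddition itself as a six-membered carbocycle (in the stepwise limit a Michael addition followed by 6-exo-trig capture of the silyloxycarbenium ion by the allenolate α-carbon). No stereocentre remains, since the acetal carbon of 13 is formed racemic and becomes aromatic C2. The step needs regioselectivity (acetal carbon to the ester-bearing alkyne carbon), secured by the ketene-acetal polarisation of the diene against the ynoate, and retention of the depside ester, secured by the two ortho substituents that shield the aroyl carbonyl from acyl transfer.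

**Step 9**
Reactants: 15 benzyl 4-({2,4-dimethoxy-6-[(2-propyl-1,3-dioxolan-2-yl)methyl]benzoyl}oxy)-2-hydroxy-6-pentylbenzoate
Product: 16 benzyl 4-{[2,4-dimethoxy-6-(2-oxopentyl)benzoyl]oxy}-2-hydroxy-6-pentylbenzoate
Conditions: 1 M aq. HCl, THF, rt
Reagents that add atoms: water, O
Why: Acid-catalysed acetal hydrolysis of a dialkyl ketone dioxolane proceeds at room temperature in dilute acid, conditions under which the hindered aryl ester and the benzyl ester should persist.

**Step 10**
Reactants: 16 benzyl 4-{[2,4-dimethoxy-6-(2-oxopentyl)benzoyl]oxy}-2-hydroxy-6-pentylbenzoate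
Product: 17 4-{[2,4-dimethoxy-6-(2-oxopentyl)benzoyl]oxy}-2-hydroxy-6-pentylbenzoic acid
Conditions: H2 (1 atm), 10% Pd/C, EtOAc, rt
Reagents that add atoms: none
Why: Hydrogenolysis of the benzyl ester over palladium is neutral and should free the decarboxylation-prone salicylic acid last, without touching the dialkyl ketone, the depside ester or the aryl ethers.

**Compound list**
1 | methyl 2,4-dimethoxy-6-methylbenzoate | COC(=O)c1c(C)cc(OC)cc1OC | starting material
2 | N-methoxy-N-methylbutanamide | CCCC(=O)N(C)OC | starting material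
3 | lithium 1-[3,5-dimethoxy-2-(methoxycarbonyl)phenyl]-2-[methoxy(methyl)amino]pentan-2-olate (racemic, transient) | [Li+].CCCC([O-])(Cc1cc(OC)cc(OC)c1C(=O)OC)N(C)OC | intermediate (not isolated)
4 | methyl 2,4-dimethoxy-6-(2-oxopentyl)benzoate | CCCC(=O)Cc1cc(OC)cc(OC)c1C(=O)OC | intermediate
5 | methyl 2,4-dimethoxy-6-[(2-propyl-1,3-dioxolan-2-yl)methyl]benzoate | CCCC1(Cc2cc(OC)cc(OC)c2C(=O)OC)OCCO1 | intermediate
6 | 2,4-dimethoxy-6-[(2-propyl-1,3-dioxolan-2-yl)methyl]benzoic acid | CCCC1(Cc2cc(OC)cc(OC)c2C(=O)O)OCCO1 | intermediate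
7 | 2,4-dimethoxy-6-[(2-propyl-1,3-dioxolan-2-yl)methyl]benzoyl chloride | CCCC1(Cc2cc(OC)cc(OC)c2C(=O)Cl)OCCO1 | intermediate
8 | methyl acetoacetate | CC(=O)CC(=O)OC | starting material
9 | methyl (2E)-3-({2,4-dimethoxy-6-[(2-propyl-1,3-dioxolan-2-yl)methyl]benzoyl}oxy)but-2-enoate | C/C(OC(=O)c1c(CC2(CCC)OCCO2)cc(OC)cc1OC)=C\C(=O)OC | intermediate
10 | 4-[(tert-butyldimethylsilyl)oxy]-4-methoxybuta-1,3-dien-2-yl 2,4-dimethoxy-6-[(2-propyl-1,3-dioxolan-2-yl)methyl]benzoate | C=C(OC(=O)c1c(CC2(CCC)OCCO2)cc(OC)cc1OC)C=C(OC)O[Si](C)(C)C(C)(C)C | intermediate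
11 | oct-2-ynoic acid | CCCCCC#CC(=O)O | starting material
12 | benzyl oct-2-ynoate | CCCCCC#CC(=O)OCc1ccccc1 | intermediate
13 | benzyl 6-[(tert-butyldimethylsilyl)oxy]-4-({2,4-dimethoxy-6-[(2-propyl-1,3-dioxolan-2-yl)methyl]benzoyl}oxy)-6-methoxy-2-pentylcyclohexa-1,4-diene-1-carboxylate (racemic at the acetal carbon) | CCCCCC1=C(C(=O)OCc2ccccc2)C(OC)(O[Si](C)(C)C(C)(C)C)C=C(OC(=O)c2c(CC3(CCC)OCCO3)cc(OC)cc2OC)C1 | intermediate (not isolated)
14 | benzyl 2-[(tert-butyldimethylsilyl)oxy]-4-({2,4-dimethoxy-6-[(2-propyl-1,3-dioxolan-2-yl)methyl]benzoyl}oxy)-6-pentylbenzoate | CCCCCc1cc(OC(=O)c2c(CC3(CCC)OCCO3)cc(OC)cc2OC)cc(O[Si](C)(C)C(C)(C)C)c1C(=O)OCc1ccccc1 | intermediate (not isolated)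
15 | benzyl 4-({2,4-dimethoxy-6-[(2-propyl-1,3-dioxolan-2-yl)methyl]benzoyl}oxy)-2-hydroxy-6-pentylbenzoate | CCCCCc1cc(OC(=O)c2c(CC3(CCC)OCCO3)cc(OC)cc2OC)cc(O)c1C(=O)OCc1ccccc1 | intermediate
16 | benzyl 4-{[2,4-dimethoxy-6-(2-oxopentyl)benzoyl]oxy}-2-hydroxy-6-pentylbenzoate | CCCCCc1cc(OC(=O)c2c(CC(=O)CCC)cc(OC)cc2OC)cc(O)c1C(=O)OCc1ccccc1 | intermediate
17 | 4-{[2,4-dimethoxy-6-(2-oxopentyl)benzoyl]oxy}-2-hydroxy-6-pentylbenzoic acid | CCCCCc1cc(OC(=O)c2c(CC(=O)CCC)cc(OC)cc2OC)cc(O)c1C(=O)O | target

**Totals**
Total step count: 10. Longest linear sequence: 9 steps (steps 1–6, 8, 9, 10); step 7 is a one-step branch.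

**Steps most likely to fail**

1. Step 8 (Proposed new method). The acyloxy-substituted diene is less electron-rich than its silyloxy relatives. It may be lost to silyl migration, protonolysis by liberated methanol or oligomerisation faster than it adds to the β-alkylated ynoate, and the acetal adduct may partly lose silanol instead of methanol. The fallback uses known chemistry, sets out from benzyl oct-2-ynoate 12 and acid chloride 7, and returns at 15. Ynoate 12 is heated with 1-methoxy-1,3-bis(trimethylsilyloxy)buta-1,3-diene (the bis-silylated form of methyl acetoacetate 8), an established resorcylate benzannulation, to give the cycloadduct benzyl 6-methoxy-2-pentyl-4,6-bis(trimethylsilyloxy)cyclohexa-1,4-diene-1-carboxylate F1. Dilute aqueous acid aromatises and desilylates this to benzyl 2,4-dihydroxy-6-pentylbenzoate F2. The 4-hydroxyl of F2, the only one not hydrogen-bonded to the ester carbonyl, is then acylated with 7 (Et3N, cat. DMAP, CH2Cl2) to give 15.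

2. Step 6 (Proposed new method). The dienolate may transfer the aroyl group from oxygen to carbon, expel the aroate towards an allenoate, or be silylated on carbon, and the base may attack the enol ester. The fallback uses known chemistry, sets out from acid chloride 7 and returns at target 17. Commercial olivetol (5-pentylbenzene-1,3-diol) is formylated under Vilsmeier–Haack conditions (POCl3, DMF; aqueous hydrolysis) to 2,4-dihydroxy-6-pentylbenzaldehyde F3. Its non-chelated 4-hydroxyl is acylated with 7 (Et3N, CH2Cl2) to give 4-formyl-3-hydroxy-5-pentylphenyl 2,4-dimethoxy-6-[(2-propyl-1,3-dioxolan-2-yl)methyl]benzoate F4. Pinnick oxidation (NaClO2, NaH2PO4, 2-methylbut-2-ene, t-BuOH/H2O) gives 4-({2,4-dimethoxy-6-[(2-propyl-1,3-dioxolan-2-yl)methyl]benzoyl}oxy)-2-hydroxy-6-pentylbenzoic acid F5. Hydrolysis of the dioxolane under the conditions of step 9 then gives 17.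

3. Step 5. The hindered, electron-rich acid chloride may be intercepted by the neighbouring dioxolane oxygen (entry into the isocoumarin manifold), may acylate carbon rather than oxygen of the acetoacetate, or may give the Z enol ester that deprotonates poorly. The fallback sets out from acid 6 and returns at 9. Acid 6 is converted with cyanuric fluoride and pyridine in CH2Cl2 into 2,4-dimethoxy-6-[(2-propyl-1,3-dioxolan-2-yl)methyl]benzoyl fluoride F6, which is far less prone to neighbouring-group attack. F6 is then combined with methyl 3-(trimethylsilyloxy)but-2-enoate and catalytic anhydrous fluoride (TBAT, THF), the fluoride-catalysed O-acylation of a silyl enol ether by an acyl fluoride, to give 9.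

**Further compounds**
F1 | step 8 | benzyl 6-methoxy-2-pentyl-4,6-bis(trimethylsilyloxy)cyclohexa-1,4-diene-1-carboxylate | CCCCCC1=C(C(=O)OCc2ccccc2)C(OC)(O[Si](C)(C)C)C=C(O[Si](C)(C)C)C1
F2 | step 8 | benzyl 2,4-dihydroxy-6-pentylbenzoate | CCCCCc1cc(O)cc(O)c1C(=O)OCc1ccccc1
F3 | step 6 | 2,4-dihydroxy-6-pentylbenzaldehyde | CCCCCc1cc(O)cc(O)c1C=O
F4 | step 6 | 4-formyl-3-hydroxy-5-pentylphenyl 2,4-dimethoxy-6-[(2-propyl-1,3-dioxolan-2-yl)methyl]benzoate | CCCCCc1cc(OC(=O)c2c(CC3(CCC)OCCO3)cc(OC)cc2OC)cc(O)c1C=O
F5 | step 6 | 4-({2,4-dimethoxy-6-[(2-propyl-1,3-dioxolan-2-yl)methyl]benzoyl}oxy)-2-hydroxy-6-pentylbenzoic acid | CCCCCc1cc(OC(=O)c2c(CC3(CCC)OCCO3)cc(OC)cc2OC)cc(O)c1C(=O)O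
F6 | step 5 | 2,4-dimethoxy-6-[(2-propyl-1,3-dioxolan-2-yl)methyl]benzoyl fluoride | CCCC1(Cc2cc(OC)cc(OC)c2C(=O)F)OCCO1
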